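You are asked how much of the charged J ends as Z.D and X together, and which change adds most.

J 0.50 M; D 0.700 equiv; time 12 min
    J ⇌ Z, rate k1*(cs1 - [Z]) while solid is left; crystals form when [Z] > cs1 (cs1 = 0.37 M, k1 = 0.010 s⁻¹)
    Z + D → Z.D (k2 = 0.041 M⁻¹ s⁻¹)
    2 Z → Z2 (k3 = 0.011 M⁻¹ s⁻¹)
    X ⇌ Z.D, rate k4*(cs4 - [Z.D]) while solid is left; crystals form when [Z.D] > cs4 (cs4 = 0.20 M, k4 = 1.5 s⁻¹)
    D ⇌ E (K5 = 3.3, k5 = 0.013 s⁻¹)
    2 J → J2 (k6 = 0.026 M⁻¹ s⁻¹)
- a species is counted by the J in it: one Z2 or J2 counts as two
- amounts and yields of Z.D count X too
- two of one species on the left: rate k times its square, two consumed each time
- given per volume of solution although it is solid: J, X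
- at the start none of J is in solution
- run time (flask): 12 min
- how much Z.D and X together there is at 12 min, in percent of the J charged
- the change that raises the amount of Z.D and X together at 12 min, in percent of the J charged most ("none" if none brings more than 2 percentage points) (south-west / north-east / north / west / none)
- amount of Z.D and X together at 12 min, in percent of the J charged, after north-east

Follow one molecule of J. At its first fork the solid either dissolves, at 0.00370 M s⁻¹ into an empty solution, or pairs into J2, at a rate that goes with the square of the solid left. Take the solid at half its charge as the typical moment: pairing then runs at 0.00325 M s⁻¹. The escape chance, the share of J that dissolves rather than pairs, is then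

escape chance = 0.00370 M s⁻¹ / (0.00370 M s⁻¹ + 0.00325 M s⁻¹) = 53.2%

A second way is a clock. Let the solid shrink by pairing, subtract what dissolving has taken, and find when nothing is left. That comes at 55.4 s, by when dissolving has taken 41.0%. The two ways part, the clock reading lower, and the clock is the one that cheats: its pairing goes on spending J that has already dissolved. So you keep 53.2%.

The second fork is for dissolved Z. D and E relax in 0.682 min, far sooner than the run ends, so you may share the D charge between them by their equilibrium constant, which gives 0.0814 M of free D if coupling took none. Coupling does take D from that pool, so this is a rough working figure and not a level the flask holds. Held at that figure, coupling is pseudo-first-order in Z, with a half-life of 3.46 min, shorter than the run. With the full stock of Z, pairing to Z2 runs 1.75 times as fast as coupling, and this ratio falls as the stock falls. Summed over that fall, coupling's share is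

ln(1 + 1.75) / 1.75 = 57.7%

Both forks together give

Z.D and X = 53.2% × 57.7% = 30.7%

That is 0.154 M of Z.D, below its solubility, so the reckoning forms no X, and north-east leaves 30.7%. Doubling D halves the ratio, while doubling the dissolution coefficient of step 1 raises the escape chance. Through both forks the first gains more, so the choice is west.

The forecast gives 34% (28% to 40%), west, and 34% after north-east, holding that “X therefore never forms and the step 4 changes do nothing”.

The simulated flask holds 29.9% of Z.D and X at 12.0 min, and 29.9% after north-east, while west gains most, 14 percentage points. Its J2 stands at 45.8%, so 54.2% of the J escaped pairing, against the escape chance of 53.2%. In the neighbour flask with 0.12 M of J, pairing at half the charge falls to 1.87 × 10⁻⁴ M s⁻¹, which puts the escape chance at 95.2%, and that flask's J2 stands at 6.49%, leaving 93.5% escaped.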